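**Retrosynthetic overview**

1. The route rests on the doubly vinylogous ester O2–C3=C4–C4a=C5(Cl)–C6=O that spans rings A and B. Its C4–C4a bond joins the α-carbon of a methyl ketone to the β-carbon of a 2,3-dichloro-enone.
2. Cutting O2–C3 and C4–C4a gives ring B as vinylogous acid chloride 24 (fragment 1; C1–O as silyl ether, C7/C8 diol as acetonide) and dienone 9 (fragment 2).
3. Fragment 2 comes from (R)-2-methylbutanoic acid by two Wittig olefinations.
4. Fragment 1: ring B is closed by a Dieckmann-type C5–C6 acylation, then chlorinated at C5 and C4a. C8a comes from an epoxide opening. C7 and C8 come from a dihydroxylation on a temporary δ-lactone (C4a–O tether, ring-closing metathesis), which replaces a reagent-controlled dihydroxylation of an open-chain (Z)-enoate, a poor substrate class for that reaction.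
5. Ring order: temporary lactone, ring B (step 14), ring A (step 17); then acetonide removal and C8 acetylation.

Key step: step 17

Assumption: (R)-2-methylbutanoic acid of high enantiomeric purity is taken as commercial; atom labels follow isochromene numbering (O2, C1, C3, C4, C4a, C5–C8, C8a) for all intermediates.

**Fragment 2**

Step 1
Reactants: 1 (R)-2-methylbutanoic acid
Product: 2 (R)-2-methylbutan-1-ol
Conditions: LiAlH4, Et2O, 0 °C → rt
Reagents that add atoms: none
Why: Hydride reduction of the acid to the primary alcohol leaves the α stereocentre untouched because no enolisable carbonyl remains.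

Step 2
Reactants: 2 (R)-2-methylbutan-1-ol; 3 ethyl 2-(triphenylphosphoranylidene)propanoate
Product: 5 ethyl (2E,4R)-2,4-dimethylhex-2-enoate, via (R)-2-methylbutanal 4 (not isolated)
Conditions: TEMPO (cat.), PhI(OAc)2, CH2Cl2, rt; then 3, rt
Reagents that add atoms: none
Why: Oxoammonium oxidation gives the epimerisable aldehyde, which is trapped at once under neutral conditions by the stabilised ylide in an E-selective Wittig olefination.

Step 3
Reactants: 5 ethyl (2E,4R)-2,4-dimethylhex-2-enoate
Product: 6 (2E,4R)-2,4-dimethylhex-2-en-1-ol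
Conditions: i-Bu2AlH, CH2Cl2, −78 °C
Reagents that add atoms: none
Why: 1,2-Reduction of the enoate by the aluminium hydride gives the allylic alcohol without touching the trisubstituted alkene.

Step 4
Reactants: 6 (2E,4R)-2,4-dimethylhex-2-en-1-ol; 7 1-(triphenylphosphoranylidene)propan-2-one
Product: 9 fragment 2 (3E,5E,7R)-5,7-dimethylnona-3,5-dien-2-one, via (2E,4R)-2,4-dimethylhex-2-enal 8 (not isolated)
Conditions: MnO2, 7, toluene, 80 °C
Reagents that add atoms: none
Why: Allylic oxidation with MnO2 and in situ Wittig olefination with the stabilised acetonyl ylide (tandem oxidation–olefination) should give the E,E-dienone, the new alkene being E as usual for stabilised ylides.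

**Fragment 1**

Step 5
Reactants: 10 (E)-but-2-en-1-ol
Product: 11 [(2R,3R)-3-methyloxiran-2-yl]methanol
Conditions: Ti(OiPr)4 (cat.), D-(−)-diisopropyl tartrate (cat.), t-BuOOH, 4 Å molecular sieves, CH2Cl2, −20 °C
Reagents that add atoms: tert-butyl hydroperoxide, CC(C)(C)OO
Why: Katsuki–Sharpless asymmetric epoxidation; with the D-(−)-tartrate the (E)-allylic alcohol is epoxidised on the face that gives the (2R,3R)-epoxy alcohol.

Step 6
Reactants: 11 [(2R,3R)-3-methyloxiran-2-yl]methanol; 12 vinylmagnesium bromide
Product: 13 (2S,3R)-2-ethenylbutane-1,3-diol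
Conditions: CuI (cat.), THF, −40 → −20 °C; NH4Cl (aq)
Reagents that add atoms: none
Why: Copper-catalysed Grignard opening of the trans-2,3-epoxy alcohol at C2 (SN2, inversion) should give the anti 2-vinyl-1,3-diol, so the future C8a centre is fixed by the epoxide while the carbinol carbon (future C4a) keeps its configuration; the minor 1,2-diol from attack at C3 is separable.

Step 7
Reactants: 13 (2S,3R)-2-ethenylbutane-1,3-diol
Product: 14 (2R,3S)-3-[(triethylsilyloxy)methyl]pent-4-en-2-ol
Conditions: Et3SiCl (1.05 equiv), imidazole, CH2Cl2, −78 °C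
Reagents that add atoms: chlorotriethylsilane, CC[Si](Cl)(CC)CC
Why: Low-temperature silylation of a 1,3-diol is selective for the primary hydroxyl (future C1–O) over the hindered secondary one.

Step 8
Reactants: 14 (2R,3S)-3-[(triethylsilyloxy)methyl]pent-4-en-2-ol; 15 methacryloyl chloride
Product: 16 (2R,3S)-3-[(triethylsilyloxy)methyl]pent-4-en-2-yl 2-methylprop-2-enoate
Conditions: Et3N, DMAP (cat.), CH2Cl2, 0 °C → rt
Reagents that add atoms: none
Why: DMAP-catalysed acylation of the secondary alcohol brings in C6, C7 and the C7 methyl and turns the C4a oxygen into a tether for the next step.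

Step 9
Reactants: 16 (2R,3S)-3-[(triethylsilyloxy)methyl]pent-4-en-2-yl 2-methylprop-2-enoate
Product: 17 (5S,6R)-3,6-dimethyl-5-[(triethylsilyloxy)methyl]-5,6-dihydro-2H-pyran-2-one
Conditions: second-generation Grubbs catalyst RuCl2(=CHPh)(H2IMes)(PCy3) (5 mol %), toluene, 80 °C
Reagents that add atoms: none
Why: Ring-closing metathesis of the methacrylate with the vinyl group forms the trisubstituted C7=C8 alkene inside a six-membered lactone, which enforces the cis arrangement of C6 and C8a that an open-chain olefination would have to select for.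

Step 10
Reactants: 17 (5S,6R)-3,6-dimethyl-5-[(triethylsilyloxy)methyl]-5,6-dihydro-2H-pyran-2-one
Product: 18 (3R,4R,5R,6R)-3,4-dihydroxy-3,6-dimethyl-5-[(triethylsilyloxy)methyl]oxan-2-one
Conditions: OsO4 (cat.), N-methylmorpholine N-oxide, acetone/H2O, rt
Reagents that add atoms: N-methylmorpholine N-oxide, C[N+]1([O-])CCOCC1; water, O
Why: Upjohn syn-dihydroxylation; on the cis-5,6-disubstituted dihydropyranone the oxidant should add to the face opposite the C8a CH2OSiEt3 group and the C4a methyl, which sets C7 and C8 with both oxygens cis to each other and trans to C1.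

Step 11
Reactants: 18 (3R,4R,5R,6R)-3,4-dihydroxy-3,6-dimethyl-5-[(triethylsilyloxy)methyl]oxan-2-one
Product: 19 acetonide of 18 (C7–O/C8–O dioxolane fused to the lactone)
Conditions: 2-methoxypropene, PPTS (cat.), CH2Cl2, 0 °C → rt
Reagents that add atoms: 2-methoxypropene, COC(C)=C
Why: Acid-catalysed ketal formation with the enol ether protects the cis tertiary/secondary diol as the dioxolane under conditions mild enough for the primary triethylsilyl ether.

Step 12
Reactants: 19 acetonide lactone
Product: 20 (4R,5R)-5-[(2S,3R)-3-hydroxy-1-(triethylsilyloxy)butan-2-yl]-N-methoxy-N,2,2,4-tetramethyl-1,3-dioxolane-4-carboxamide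
Conditions: MeNHOMe·HCl, i-PrMgCl, THF, −20 °C → rt
Reagents that add atoms: N,O-dimethylhydroxylamine hydrochloride, CNOC.Cl
Why: Weinreb aminolysis of the lactone by the magnesium amide opens the ring irreversibly, frees the C4a hydroxyl and leaves C6 as an acylating group that cannot enolise.

Step 13
Reactants: 20 hydroxy Weinreb amide
Product: 21 (4R,5R)-N-methoxy-N,2,2,4-tetramethyl-5-[(2R)-3-oxo-1-(triethylsilyloxy)butan-2-yl]-1,3-dioxolane-4-carboxamide
Conditions: Dess–Martin periodinane, NaHCO3, CH2Cl2, 0 °C → rt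
Reagents that add atoms: none
Why: Buffered Dess–Martin oxidation of the secondary alcohol gives the C4a methyl ketone under non-basic conditions that should not epimerise the adjacent C8a centre.

Step 14
Reactants: 21 keto Weinreb amide
Product: 22 (3aR,7R,7aR)-2,2,3a-trimethyl-7-[(triethylsilyloxy)methyl]tetrahydro-1,3-benzodioxole-4,6-dione
Conditions: LiN(SiMe3)2 (2.2 equiv), THF, −78 → −20 °C; AcOH
Reagents that add atoms: none
Why: Kinetic deprotonation of the methyl ketone at C5 and intramolecular Claisen (Dieckmann-type) acylation by the Weinreb amide closes ring B through the C5–C6 bond; C7 carries no hydrogen and C8a is not deprotonated under kinetic control.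

Step 15
Reactants: 22 ring B 1,3-dione
Product: 23 5-chloro derivative of 22 (drawn as the C4a enol)
Conditions: N-chlorosuccinimide (1.0 equiv), CH2Cl2, 0 °C
Reagents that add atoms: N-chlorosuccinimide, O=C1CCC(=O)N1Cl
Why: Electrophilic chlorination of the enolised 1,3-dione takes place at C5, the only carbon between the two carbonyls.

Step 16
Reactants: 23 5-chloro-1,3-dione
Product: 24 fragment 1 (3aR,7R,7aR)-5,6-dichloro-2,2,3a-trimethyl-7-[(triethylsilyloxy)methyl]-7,7a-dihydro-1,3-benzodioxol-4(3aH)-one
Conditions: (COCl)2, DMF (cat.), CH2Cl2, 0 °C → rt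
Reagents that add atoms: oxalyl chloride, O=C(Cl)C(Cl)=O
Why: Vilsmeier-type activation of the more accessible C4a enol oxygen and addition–elimination of chloride gives the vinylogous acid chloride with the C6 carbonyl (next to quaternary C7) retained, the regiochemistry known for cyclohexane-1,3-diones with a quaternary carbon beside one carbonyl.

**Fragment union and end game**

Step 17
Reactants: 24 fragment 1; 9 fragment 2
Product: 29 7,8-O-isopropylidene derivative of the 8-O-deacetyl target, via lithium enolate 25 (not isolated), via coupled enedione silyl ether 26 (not isolated), via hydroxy enedione 27 (not isolated), via cyclic hemiketal 28 (not isolated)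
Conditions: 9 (2.2 equiv), LiN(iPr)2 (2.2 equiv), THF, −78 °C; 24, −78 → −40 °C; then 1 M HCl (aq), THF, 0 °C → rt
Reagents that add atoms: none
Why: Kinetic deprotonation of the methyl group of 9 gives the cross-conjugated lithium dienolate 25, whose α-carbon adds to C4a of 24; the resulting C5/C6 enolate expels the C4a chloride (addition–elimination, a vinylogous acyl substitution), and the new C4 methylene of 26, flanked by the C3 ketone and the chloro-enone, is deprotonated at once, which is why a second equivalent of 25 is supplied as the base. The closest known reaction type is the substitution of β-chloro-enones by ketone enolates followed by acid cyclodehydration of a δ-hydroxy ketone to a cyclic enol ether. Aqueous HCl reprotonates the dienolate and cleaves the primary triethylsilyl ether (27), the C1 hydroxyl adds to the C3 carbonyl in a 6-exo-trig hemiketalisation (28), and loss of water toward C4 gives ring A as the enol ether conjugated with the chloro-enone. No stereocentre is formed, since the hemiketal carbon becomes sp2, and C8a should be untouched because the acidic site of the coupled product is C4. The step needs C-attack at C4a and not at the C6 carbonyl or at C5: C6 is screened by quaternary C7 and the C5 chlorine, and only the C4a chlorine is vinylogous to the carbonyl. Should C8a epimerise, the trans arrangement of C1 and the C8 oxygen already present is the one expected to be favoured on the cis-fused dioxolane.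

Step 18
Reactants: 29 7,8-O-isopropylidene bicycle
Product: 30 (7R,8R,8aR)-5-chloro-3-[(1E,3E,5R)-3,5-dimethylhepta-1,3-dien-1-yl]-7,8-dihydroxy-7-methyl-1,7,8,8a-tetrahydro-6H-isochromen-6-one
Conditions: CF3CO2H/H2O (9:1), 0 °C
Reagents that add atoms: none
Why: Aqueous acid hydrolysis of the dioxolane; the vinylogous ester of ring A is a poor enol ether and should tolerate the short exposure, and quaternary C7 blocks dehydration toward an aromatic ring.

Step 19
Reactants: 30 C7,C8-diol
Product: 31 target, (7R,8R,8aR)-5-chloro-3-[(1E,3E,5R)-3,5-dimethylhepta-1,3-dien-1-yl]-7-hydroxy-7-methyl-6-oxo-6,7,8,8a-tetrahydro-1H-isochromen-8-yl acetate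
Conditions: Ac2O, pyridine, 0 °C → rt
Reagents that add atoms: acetic anhydride, CC(=O)OC(C)=O
Why: Acetylation in pyridine without DMAP distinguishes the secondary C8 hydroxyl from the tertiary C7 hydroxyl.

**Compound list**

1 | (R)-2-methylbutanoic acid | CC[C@@H](C)C(O)=O | starting material
2 | (R)-2-methylbutan-1-ol | CC[C@@H](C)CO | intermediate
3 | ethyl 2-(triphenylphosphoranylidene)propanoate | CCOC(=O)C(C)=P(c1ccccc1)(c1ccccc1)c1ccccc1 | starting material
4 | (R)-2-methylbutanal | CC[C@@H](C)C=O | intermediate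
5 | ethyl (2E,4R)-2,4-dimethylhex-2-enoate | CC[C@@H](C)/C=C(\C)C(=O)OCC | intermediate
6 | (2E,4R)-2,4-dimethylhex-2-en-1-ol | CC[C@@H](C)/C=C(\C)CO | intermediate
7 | 1-(triphenylphosphoranylidene)propan-2-one | CC(=O)C=P(c1ccccc1)(c1ccccc1)c1ccccc1 | starting material
8 | (2E,4R)-2,4-dimethylhex-2-enal | CC[C@@H](C)/C=C(\C)C=O | intermediate
9 | fragment 2, (3E,5E,7R)-5,7-dimethylnona-3,5-dien-2-one | CC[C@@H](C)/C=C(C)/C=C/C(C)=O | intermediate
10 | (E)-but-2-en-1-ol | C/C=C/CO | starting material
11 | [(2R,3R)-3-methyloxiran-2-yl]methanol | C[C@H]1O[C@@H]1CO | intermediate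
12 | vinylmagnesium bromide | C=C[Mg]Br | starting material
13 | (2S,3R)-2-ethenylbutane-1,3-diol | C[C@@H](O)[C@@H](C=C)CO | intermediate
14 | (2R,3S)-3-[(triethylsilyloxy)methyl]pent-4-en-2-ol | C[C@@H](O)[C@@H](C=C)CO[Si](CC)(CC)CC | intermediate
15 | methacryloyl chloride | CC(=C)C(Cl)=O | starting material
16 | (2R,3S)-3-[(triethylsilyloxy)methyl]pent-4-en-2-yl 2-methylprop-2-enoate | C[C@@H](OC(=O)C(C)=C)[C@@H](C=C)CO[Si](CC)(CC)CC | intermediate
17 | (5S,6R)-3,6-dimethyl-5-[(triethylsilyloxy)methyl]-5,6-dihydro-2H-pyran-2-one | C[C@H]1OC(=O)C(C)=C[C@H]1CO[Si](CC)(CC)CC | intermediate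
18 | (3R,4R,5R,6R)-3,4-dihydroxy-3,6-dimethyl-5-[(triethylsilyloxy)methyl]oxan-2-one | C[C@H]1OC(=O)[C@](C)(O)[C@H](O)[C@H]1CO[Si](CC)(CC)CC | intermediate
19 | acetonide of 18, (3aR,6R,7S,7aR)-2,2,3a,6-tetramethyl-7-[(triethylsilyloxy)methyl]tetrahydro-4H-[1,3]dioxolo[4,5-c]pyran-4-one | C[C@H]1OC(=O)[C@](C)(OC(C)(C)O2)[C@H]2[C@H]1CO[Si](CC)(CC)CC | intermediate
20 | (4R,5R)-5-[(2S,3R)-3-hydroxy-1-(triethylsilyloxy)butan-2-yl]-N-methoxy-N,2,2,4-tetramethyl-1,3-dioxolane-4-carboxamide | CON(C)C(=O)[C@](C)(OC(C)(C)O1)[C@H]1[C@@H](CO[Si](CC)(CC)CC)[C@@H](C)O | intermediate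
21 | (4R,5R)-N-methoxy-N,2,2,4-tetramethyl-5-[(2R)-3-oxo-1-(triethylsilyloxy)butan-2-yl]-1,3-dioxolane-4-carboxamide | CON(C)C(=O)[C@](C)(OC(C)(C)O1)[C@H]1[C@@H](CO[Si](CC)(CC)CC)C(C)=O | intermediate
22 | (3aR,7R,7aR)-2,2,3a-trimethyl-7-[(triethylsilyloxy)methyl]tetrahydro-1,3-benzodioxole-4,6-dione | O=C1CC(=O)[C@](C)(OC(C)(C)O2)[C@H]2[C@H]1CO[Si](CC)(CC)CC | intermediate
23 | 5-chloro derivative of 22, drawn as the C4a enol | OC1=C(Cl)C(=O)[C@](C)(OC(C)(C)O2)[C@H]2[C@H]1CO[Si](CC)(CC)CC | intermediate
24 | fragment 1, (3aR,7R,7aR)-5,6-dichloro-2,2,3a-trimethyl-7-[(triethylsilyloxy)methyl]-7,7a-dihydro-1,3-benzodioxol-4(3aH)-one | ClC1=C(Cl)C(=O)[C@](C)(OC(C)(C)O2)[C@H]2[C@H]1CO[Si](CC)(CC)CC | intermediate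
25 | lithium (3E,5E,7R)-5,7-dimethylnona-1,3,5-trien-2-olate | CC[C@@H](C)/C=C(C)/C=C/C(=C)O[Li] | intermediate
26 | C4–C4a coupled enedione, C1 triethylsilyl ether | CC[C@@H](C)/C=C(C)/C=C/C(=O)CC1=C(Cl)C(=O)[C@](C)(OC(C)(C)O2)[C@H]2[C@H]1CO[Si](CC)(CC)CC | intermediate
27 | C4–C4a coupled enedione, free C1 alcohol | CC[C@@H](C)/C=C(C)/C=C/C(=O)CC1=C(Cl)C(=O)[C@](C)(OC(C)(C)O2)[C@H]2[C@H]1CO | intermediate
28 | C3 hemiketal of 27 (either C3 epimer) | CC[C@@H](C)/C=C(C)/C=C/C1(O)CC2=C(Cl)C(=O)[C@](C)(OC(C)(C)O3)[C@H]3[C@H]2CO1 | intermediate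
29 | 7,8-O-isopropylidene derivative of the 8-O-deacetyl target, (7R,8R,8aR) | CC[C@@H](C)/C=C(C)/C=C/C1=CC2=C(Cl)C(=O)[C@](C)(OC(C)(C)O3)[C@H]3[C@H]2CO1 | intermediate
30 | (7R,8R,8aR)-5-chloro-3-[(1E,3E,5R)-3,5-dimethylhepta-1,3-dien-1-yl]-7,8-dihydroxy-7-methyl-1,7,8,8a-tetrahydro-6H-isochromen-6-one | CC[C@@H](C)/C=C(C)/C=C/C1=CC2=C(Cl)C(=O)[C@](C)(O)[C@H](O)[C@H]2CO1 | intermediate
31 | (7R,8R,8aR)-5-chloro-3-[(1E,3E,5R)-3,5-dimethylhepta-1,3-dien-1-yl]-7-hydroxy-7-methyl-6-oxo-6,7,8,8a-tetrahydro-1H-isochromen-8-yl acetate | CC[C@@H](C)/C=C(C)/C=C/C1=CC2=C(Cl)C(=O)[C@](C)(O)[C@H](OC(C)=O)[C@H]2CO1 | target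

**Step count**

Total: 19 steps. Longest linear sequence: 15 steps (steps 5–19, from (E)-but-2-en-1-ol).

**Steps most likely to fail**

Step 17. Proton transfer may outrun carbon–carbon bond formation: the enolate can remove the C8a proton of 24 (vinylogous enolisation), after which the C8 alkoxide of the acetonide is expelled. The enolate may also attack the C6 carbonyl, or equilibrate toward the extended trienolate with loss of the side-chain configuration. The fallback sets out from 9 and 24 and returns at 29. Ketone 9 is converted through its enol phosphate (LiN(iPr)2, ClP(O)(OEt)2; then LiN(iPr)2) into (3E,5E,7R)-5,7-dimethylnona-3,5-dien-1-yne F1. Sonogashira coupling with 24 (PdCl2(PPh3)2, CuI, Et3N), which should engage only the activated C4a chloride, gives the C4a-alkynyl chloro-enone F2. Bu4NF/AcOH frees the C1 alcohol F3, and 6-endo-dig addition of this hydroxyl to the distal alkyne carbon (AgOSO2CF3 or Ph3PAuNTf2 as catalyst) closes ring A to 29.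

Step 14. Acylation at the hindered amide carbonyl may be slow enough for the kinetic methyl enolate to equilibrate to the C8a enolate, which leads to β-elimination of the silyloxide or the C8 alkoxide, or to epimerisation at C8a. The fallback sets out from 19 and returns at 22. Reduction of lactone 19 with LiAlH4 gives the C6,C4a-diol F4. Dess–Martin oxidation of both hydroxyls gives the keto aldehyde F5, whose C6 aldehyde cannot enolise and is far more electrophilic than the amide. Intramolecular aldol addition of the methyl ketone (LiN(SiMe3)2, THF, −78 °C) closes ring B as the β-hydroxy ketone F6, and a second Dess–Martin oxidation gives dione 22.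

Step 16. Chloride may be delivered to the wrong enol terminus (C6), or the silyl ether may be lost to HCl and the chloroiminium reagent. The fallback sets out from 23 and returns at 29. O-Sulfonylation of 23 (TsCl, Et3N, DMAP cat., CH2Cl2, −20 °C) acylates the enol oxygen directly, so the regiochemistry is decided by access to oxygen and not by attack of chloride at a crowded carbon. The C4a enol tosylate F7 is separable from its isomer, which can be hydrolysed back to 23, and F7 takes the place of 24 in step 17 to give 29.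

**Further compounds**

F1 | step 17 | (3E,5E,7R)-5,7-dimethylnona-3,5-dien-1-yne | CC[C@@H](C)/C=C(C)/C=C/C#C
F2 | step 17 | C4a-alkynyl chloro-enone, C1 triethylsilyl ether | CC[C@@H](C)/C=C(C)/C=C/C#CC1=C(Cl)C(=O)[C@](C)(OC(C)(C)O2)[C@H]2[C@H]1CO[Si](CC)(CC)CC
F3 | step 17 | C4a-alkynyl chloro-enone, free C1 alcohol | CC[C@@H](C)/C=C(C)/C=C/C#CC1=C(Cl)C(=O)[C@](C)(OC(C)(C)O2)[C@H]2[C@H]1CO
F4 | step 14 | C6,C4a-diol from reduction of 19 | OC[C@](C)(OC(C)(C)O1)[C@H]1[C@@H](CO[Si](CC)(CC)CC)[C@@H](C)O
F5 | step 14 | C6 aldehyde, C4a methyl ketone | O=C[C@](C)(OC(C)(C)O1)[C@H]1[C@@H](CO[Si](CC)(CC)CC)C(C)=O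
F6 | step 14 | ring B β-hydroxy ketone (C6 carbinol, either epimer) | O=C1CC(O)[C@](C)(OC(C)(C)O2)[C@H]2[C@H]1CO[Si](CC)(CC)CC
F7 | step 16 | C4a enol p-toluenesulfonate of 23 | Cc1ccc(cc1)S(=O)(=O)OC1=C(Cl)C(=O)[C@](C)(OC(C)(C)O2)[C@H]2[C@H]1CO[Si](CC)(CC)CC
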